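**Retrosynthetic overview**

1. Locants are chamigrane locants: ring A = C6 (spiro), C7 (bears C14), C8, C9, C10, C11 (bears methyls C12, C13); ring B = C6, C5, C4, C3 (bears methyl C15), C2, C1. The route rests on two features: C3 is the only oxygen-bearing carbon of ring B and lies 1,4 to spiro C6, so ring B is a reduced para-substituted phenol with C6 as its ipso carbon; and the run C14–C7–C8–C9 of ring A is an alk-2-ynoyl chain (C9 carbonyl, C7 β-carbon), carried here with a silyloxy group on C14.
2. Key disconnection C6–C7: ring B is present from the start as the arene of phenol ynone 9; dearomative ipso-cyclisation closes ring A and gives the achiral spiro trienedione 10.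
3. Ring B is then desymmetrised: asymmetric conjugate reduction of C4=C5 sets C6, and 1,4-hydrosilylation of C1=C2 stores the C2 regiochemistry as the C2=C3 silyl enol ether 13. While C2 is still sp2, C10–Br and C9–OH are set in ring A by conformational relay from C6 and become configurationally fixed.
4. Ring B is completed by NCS at C2 and MeMgBr at C3 (C15). The C14 oxygen is finally exchanged for the C7=C14 methylene by reductive 1,3-transposition, because an α'-bromo ketone would not survive base deconjugation of a C14-methyl enone.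
5. Precursor 9 comes from Friedel–Crafts alkylation of anisole with 3-methylbut-2-enoic acid, demethylation, Weinreb amide formation and addition of the lithium acetylide of silylated prop-2-yn-1-ol.

Key step: step 6

Assumption: the sense of induction of the ligand in step 7 is not predicted here; (R)-DTBM-SEGPHOS is written, and its antipode is taken if the first run reduces the other enantiotopic alkene.

**Route**

Step 1
Reactants: 1 anisole; 2 3-methylbut-2-enoic acid
Product: 3 3-(4-methoxyphenyl)-3-methylbutanoic acid
Conditions: AlCl3 (2.5 equiv), anisole (excess), CH2Cl2, 0 °C to 23 °C; aq. HCl work-up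
Reagents that add atoms: none
Why: Friedel–Crafts alkylation: the AlCl3-activated acid gives a tertiary cation at its C3, which anisole should capture at the para position for steric reasons.

Step 2
Reactants: 3 3-(4-methoxyphenyl)-3-methylbutanoic acid
Product: 4 3-(4-hydroxyphenyl)-3-methylbutanoic acid
Conditions: BBr3 (3 equiv), CH2Cl2, −78 °C to 23 °C; H2O work-up
Reagents that add atoms: none
Why: Lewis acid cleavage of an aryl methyl ether: boron binds the ether oxygen and bromide attacks the methyl group, and hydrolysis returns the phenol and the acid.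

Step 3
Reactants: 4 3-(4-hydroxyphenyl)-3-methylbutanoic acid
Product: 5 3-(4-hydroxyphenyl)-N-methoxy-N,3-dimethylbutanamide
Conditions: MeNHOMe·HCl, EDC·HCl, HOBt, i-Pr2NEt, CH2Cl2, 0 °C to 23 °C
Reagents that add atoms: N,O-dimethylhydroxylamine hydrochloride, CNOC.Cl
Why: Carbodiimide amide coupling to the Weinreb amide: the amine should outcompete the phenol for the active ester.

Step 4
Reactants: 6 prop-2-yn-1-ol
Product: 7 tert-butyl(diphenyl)(prop-2-yn-1-yloxy)silane
Conditions: t-BuPh2SiCl, imidazole, CH2Cl2, 23 °C
Reagents that add atoms: tert-butyl(chloro)diphenylsilane, CC(C)(C)[Si](Cl)(c1ccccc1)c1ccccc1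
Why: Silylation of a primary alcohol with imidazole as base and nucleophilic catalyst; the robust silyl ether is chosen to survive steps 5 to 12.

Step 5
Reactants: 5 3-(4-hydroxyphenyl)-N-methoxy-N,3-dimethylbutanamide; 7 tert-butyl(diphenyl)(prop-2-yn-1-yloxy)silane
Product: 9 1-{[tert-butyl(diphenyl)silyl]oxy}-6-(4-hydroxyphenyl)-6-methylhept-2-yn-4-one, via lithium acetylide 8 (not isolated)
Conditions: 7 (2.6 equiv), n-BuLi (2.5 equiv), THF, −78 °C; then 5, −78 °C to 0 °C; AcOH, −78 °C
Reagents that add atoms: none
Why: Weinreb ketone synthesis: the first equivalent of acetylide deprotonates the phenol, the second adds to the amide, and the chelated tetrahedral adduct should prevent over-addition and keep the ynone masked from the phenoxide until the acid quench.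

Step 6
Reactants: 9 1-{[tert-butyl(diphenyl)silyl]oxy}-6-(4-hydroxyphenyl)-6-methylhept-2-yn-4-one
Product: 10 1-({[tert-butyl(diphenyl)silyl]oxy}methyl)-5,5-dimethylspiro[5.5]undeca-1,7,10-triene-3,9-dione
Conditions: AgOSO2CF3 (10 mol%), CH2Cl2, 23 °C
Reagents that add atoms: none
Why: The silver salt activates the alkyne as a π-acid and the ynone carbonyl polarises it so that C7 is the electrophilic carbon; the phenol carbon para to oxygen (C6) attacks C7 anti to silver, which forms the C6–C7 bond and an O-protonated spiro dienone with a vinyl–silver bond at C8. Loss of the phenolic proton should give the cross-conjugated dienone of ring B, and protodemetalation at C8 should give the C7=C8 enone and return the catalyst. The closest known reaction type is the silver- or acid-promoted dearomative ipso-cyclisation of phenol- and anisole-tethered ynones to spiro[4.5]trienones; with one more tether atom the closure of ring A is here a 6-endo-dig cyclisation. No stereocentre is formed, because ring B is still symmetric, C6 is not stereogenic and 10 is achiral. Ipso attack should win over ortho attack because the ortho carbons could only close a seven-membered ring, and C7 should win over C8 because a 5-exo closure at C8 would run against the ynone polarisation. The phenolic oxygen is held too far from the alkyne to add, the geminal methyls on C11 compress the tether toward the reactive conformation, and the C14 silyl ether is a spectator.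

Step 7
Reactants: 10 1-({[tert-butyl(diphenyl)silyl]oxy}methyl)-5,5-dimethylspiro[5.5]undeca-1,7,10-triene-3,9-dione
Product: 12 (6R)-14-[tert-butyl(diphenyl)silyl]oxy-15-norchamigra-1,7-diene-3,9-dione, via silyl dienol ether 11 (not isolated)
Conditions: Cu(OAc)2 (5 mol%), (R)-DTBM-SEGPHOS (5.5 mol%), (EtO)2MeSiH (1.1 equiv), toluene, −20 °C; then 1 M HCl, THF, 0 °C
Reagents that add atoms: none
Why: Copper hydride-catalysed asymmetric conjugate reduction used as a desymmetrisation of a 4,4-disubstituted cyclohexadienone: the ligated CuH should add hydride to C5 of one of the two enantiotopic alkenes, told apart by sp2 C7 and quaternary C11 on C6, which sets C6 (6R); the silyl dienol ether 11 is no longer an acceptor, so the C1=C2 alkene survives, and the fully substituted C7 shields the ring A enone.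

Step 8
Reactants: 12 (6R)-14-[tert-butyl(diphenyl)silyl]oxy-15-norchamigra-1,7-diene-3,9-dione
Product: 13 (6R)-14-[tert-butyl(diphenyl)silyl]oxy-3-(triethylsilyl)oxy-15-norchamigra-2,7-dien-9-one
Conditions: RhCl(PPh3)3 (2 mol%), Et3SiH (1.5 equiv), toluene, 50 °C; chromatography on Et3N-treated silica
Reagents that add atoms: triethylsilane, CC[SiH](CC)CC
Why: Rh-catalysed 1,4-hydrosilylation of an enone: hydride goes to C1 and silicon to oxygen, so the enol ether forms regiospecifically as C2=C3, which fixes where chlorine will go and keeps C6 stereogenic; the ring A enone is shielded at its fully substituted β-carbon C7.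

Step 9
Reactants: 13 (6R)-14-[tert-butyl(diphenyl)silyl]oxy-3-(triethylsilyl)oxy-15-norchamigra-2,7-dien-9-one
Product: 15 (6S,10S)-10-bromo-14-[tert-butyl(diphenyl)silyl]oxy-3-(triethylsilyl)oxy-15-norchamigra-2,7-dien-9-one, via lithium enolate 14 (not isolated)
Conditions: LiN(i-Pr)2 (1.05 equiv), THF, −78 °C; then N-bromosuccinimide (1.0 equiv), −78 °C; AcOH quench
Reagents that add atoms: N-bromosuccinimide, O=C1CCC(=O)N1Br
Why: Kinetic α'-deprotonation of the ring A enone (as with isophorone) gives the cross-conjugated C9=C10 lithium enolate, which N-bromosuccinimide should brominate far faster than the ring B silyl enol ether; because sp2 C2 has no axial hydrogen, C14 on the ring B-axial C7 tilts over the C1–C2 edge, which puts C5 axial on ring A, so bromine should enter C10 anti to C5 and end equatorial and cis to C1 (10S), which is also the more stable epimer (the C6 descriptor changes only through CIP priority).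

Step 10
Reactants: 15 (6S,10S)-10-bromo-14-[tert-butyl(diphenyl)silyl]oxy-3-(triethylsilyl)oxy-15-norchamigra-2,7-dien-9-one
Product: 16 (6S,9R,10S)-10-bromo-14-[tert-butyl(diphenyl)silyl]oxy-3-(triethylsilyl)oxy-15-norchamigra-2,7-dien-9-ol
Conditions: i-Bu2AlH (1.2 equiv), CH2Cl2, −78 °C; aq. potassium sodium tartrate work-up
Reagents that add atoms: none
Why: 1,2-Reduction of the enone by the aluminium hydride: the axial methyl on C11 blocks the axial trajectory at C9, so hydride should arrive from the C5 side and give the axial carbinol cis to the equatorial bromide (9R), after which C10 can no longer epimerise; the silyl enol ether, the silyl ether and the C–Br bond are inert at −78 °C.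

Step 11
Reactants: 16 (6S,9R,10S)-10-bromo-14-[tert-butyl(diphenyl)silyl]oxy-3-(triethylsilyl)oxy-15-norchamigra-2,7-dien-9-ol
Product: 17 (2S,6S,9R,10S)-10-bromo-2-chloro-9-hydroxy-14-[tert-butyl(diphenyl)silyl]oxy-15-norchamigr-7-en-3-one
Conditions: N-chlorosuccinimide (1.05 equiv), NaHCO3, THF–H2O, 0 °C
Reagents that add atoms: N-chlorosuccinimide, O=C1CCC(=O)N1Cl
Why: Electrophilic α-chlorination of a silyl enol ether, regiospecific for C2: the reagent should add anti to the axial C7 arm and its C14 substituent, giving the equatorial chloride trans to C7 (2S), which is also the epimer favoured on any equilibration.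

Step 12
Reactants: 17 (2S,6S,9R,10S)-10-bromo-2-chloro-9-hydroxy-14-[tert-butyl(diphenyl)silyl]oxy-15-norchamigr-7-en-3-one
Product: 18 (2S,3R,6S,9R,10S)-10-bromo-2-chloro-14-[tert-butyl(diphenyl)silyl]oxychamigr-7-ene-3,9-diol
Conditions: CeCl3 (anhydrous, 4 equiv), MeMgBr (4 equiv), THF, −78 °C to −40 °C; aq. NH4Cl
Reagents that add atoms: methylmagnesium bromide, C[Mg]Br
Why: Cerium-modified Grignard addition to the only ketone left: CeCl3 suppresses enolisation of the α-chloro ketone, and methyl should add equatorially and anti to the C2 chloride, giving the axial tertiary alcohol cis to chlorine (3R), the usual outcome for 2-chlorocyclohexanones; a cis halohydrin alkoxide cannot close to an epoxide.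

Step 13
Reactants: 18 (2S,3R,6S,9R,10S)-10-bromo-2-chloro-14-[tert-butyl(diphenyl)silyl]oxychamigr-7-ene-3,9-diol
Product: 19 (2S,3R,6S,9R,10S)-10-bromo-2-chlorochamigr-7-ene-3,9,14-triol
Conditions: n-Bu4NF, AcOH, THF, 0 °C to 23 °C
Reagents that add atoms: none
Why: Fluoride cleavage of the silyl ether, buffered with acetic acid so that the two cis halohydrins see no free alkoxide.

Step 14
Reactants: 19 (2S,3R,6S,9R,10S)-10-bromo-2-chlorochamigr-7-ene-3,9,14-triol
Product: 22 (2S,3R,6S,9R,10S)-10-bromo-2-chlorochamigr-7(14)-ene-3,9-diol, via sulfonylhydrazine adduct 20 (not isolated), via allylic diazene 21 (not isolated)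
Conditions: PPh3, diethyl azodicarboxylate, 2-nitrobenzenesulfonylhydrazide (1.2 equiv each), N-methylmorpholine, −30 °C, then 23 °C
Reagents that add atoms: none
Why: Reductive 1,3-transposition of an allylic alcohol: Mitsunobu displacement of the primary C14 hydroxyl by the sulfonylhydrazide, loss of sulfinic acid to the monoalkyl diazene and retro-ene loss of N2 should deliver hydrogen to C8 and move the alkene to C7=C14; the hindered secondary C9 and tertiary C3 hydroxyls should not enter the Mitsunobu step, and no stereocentre is touched.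

**Compound list**

1 | anisole | COc1ccccc1 | starting material
2 | 3-methylbut-2-enoic acid | CC(C)=CC(=O)O | starting material
3 | 3-(4-methoxyphenyl)-3-methylbutanoic acid | COc1ccc(cc1)C(C)(C)CC(=O)O | intermediate
4 | 3-(4-hydroxyphenyl)-3-methylbutanoic acid | OC(=O)CC(C)(C)c1ccc(O)cc1 | intermediate
5 | 3-(4-hydroxyphenyl)-N-methoxy-N,3-dimethylbutanamide | CON(C)C(=O)CC(C)(C)c1ccc(O)cc1 | intermediate
6 | prop-2-yn-1-ol | C#CCO | starting material
7 | tert-butyl(diphenyl)(prop-2-yn-1-yloxy)silane | C#CCO[Si](c1ccccc1)(c1ccccc1)C(C)(C)C | intermediate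
8 | lithium acetylide of 7 | [Li]C#CCO[Si](c1ccccc1)(c1ccccc1)C(C)(C)C | intermediate (not isolated)
9 | 1-{[tert-butyl(diphenyl)silyl]oxy}-6-(4-hydroxyphenyl)-6-methylhept-2-yn-4-one (key-step precursor) | CC(C)(C)[Si](c1ccccc1)(c1ccccc1)OCC#CC(=O)CC(C)(C)c1ccc(O)cc1 | intermediate
10 | 1-({[tert-butyl(diphenyl)silyl]oxy}methyl)-5,5-dimethylspiro[5.5]undeca-1,7,10-triene-3,9-dione (key-step product, achiral) | CC(C)(C)[Si](c1ccccc1)(c1ccccc1)OCC1=CC(=O)CC(C)(C)C12C=CC(=O)C=C2 | intermediate
11 | (6R)-3-[diethoxy(methyl)silyl]oxy-14-[tert-butyl(diphenyl)silyl]oxy-15-norchamigra-1,3,7-trien-9-one (ring B silyl dienol ether, C1=C2 and C3=C4) | CC(C)(C)[Si](c1ccccc1)(c1ccccc1)OCC1=CC(=O)CC(C)(C)[C@]12CC=C(O[Si](C)(OCC)OCC)C=C2 | intermediate (not isolated)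
12 | (6R)-14-[tert-butyl(diphenyl)silyl]oxy-15-norchamigra-1,7-diene-3,9-dione (ring B enone C1=C2–C3=O, ring A enone C7=C8–C9=O) | CC(C)(C)[Si](c1ccccc1)(c1ccccc1)OCC1=CC(=O)CC(C)(C)[C@]12CCC(=O)C=C2 | intermediate
13 | (6R)-14-[tert-butyl(diphenyl)silyl]oxy-3-(triethylsilyl)oxy-15-norchamigra-2,7-dien-9-one | CC(C)(C)[Si](c1ccccc1)(c1ccccc1)OCC1=CC(=O)CC(C)(C)[C@]12CCC(O[Si](CC)(CC)CC)=CC2 | intermediate
14 | lithium C9=C10 enolate of 13 (6R) | CC(C)(C)[Si](c1ccccc1)(c1ccccc1)OCC1=CC(O[Li])=CC(C)(C)[C@]12CCC(O[Si](CC)(CC)CC)=CC2 | intermediate (not isolated)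
15 | (6S,10S)-10-bromo-14-[tert-butyl(diphenyl)silyl]oxy-3-(triethylsilyl)oxy-15-norchamigra-2,7-dien-9-one | CC(C)(C)[Si](c1ccccc1)(c1ccccc1)OCC1=CC(=O)[C@@H](Br)C(C)(C)[C@]12CCC(O[Si](CC)(CC)CC)=CC2 | intermediate
16 | (6S,9R,10S)-10-bromo-14-[tert-butyl(diphenyl)silyl]oxy-3-(triethylsilyl)oxy-15-norchamigra-2,7-dien-9-ol | CC(C)(C)[Si](c1ccccc1)(c1ccccc1)OCC1=C[C@@H](O)[C@@H](Br)C(C)(C)[C@]12CCC(O[Si](CC)(CC)CC)=CC2 | intermediate
17 | (2S,6S,9R,10S)-10-bromo-2-chloro-9-hydroxy-14-[tert-butyl(diphenyl)silyl]oxy-15-norchamigr-7-en-3-one | CC(C)(C)[Si](c1ccccc1)(c1ccccc1)OCC1=C[C@@H](O)[C@@H](Br)C(C)(C)[C@]12CCC(=O)[C@@H](Cl)C2 | intermediate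
18 | (2S,3R,6S,9R,10S)-10-bromo-2-chloro-14-[tert-butyl(diphenyl)silyl]oxychamigr-7-ene-3,9-diol | CC(C)(C)[Si](c1ccccc1)(c1ccccc1)OCC1=C[C@@H](O)[C@@H](Br)C(C)(C)[C@]12CC[C@@](C)(O)[C@@H](Cl)C2 | intermediate
19 | (2S,3R,6S,9R,10S)-10-bromo-2-chlorochamigr-7-ene-3,9,14-triol | OCC1=C[C@@H](O)[C@@H](Br)C(C)(C)[C@]12CC[C@@](C)(O)[C@@H](Cl)C2 | intermediate
20 | N-(C14-allyl)-N-(2-nitrobenzenesulfonyl)hydrazine derived from 19 | NN(CC1=C[C@@H](O)[C@@H](Br)C(C)(C)[C@]12CC[C@@](C)(O)[C@@H](Cl)C2)S(=O)(=O)c1ccccc1[N+](=O)[O-] | intermediate (not isolated)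
21 | C14 monoalkyl diazene derived from 20 | N=NCC1=C[C@@H](O)[C@@H](Br)C(C)(C)[C@]12CC[C@@](C)(O)[C@@H](Cl)C2 | intermediate (not isolated)
22 | (2S,3R,6S,9R,10S)-10-bromo-2-chlorochamigr-7(14)-ene-3,9-diol | C=C1C[C@@H](O)[C@@H](Br)C(C)(C)[C@]12CC[C@@](C)(O)[C@@H](Cl)C2 | target

**Step count and risks**

Total steps: 14. Longest linear sequence: 13 (steps 1 to 3 and 5 to 14, from anisole).

Steps most likely to fail:

1. Step 6 (key step). The six-membered closure may be slower than the known five-membered cases, so that hydration of the ynone, intermolecular addition of the phenol to the ynone or acid-induced dienone–phenol rearrangement of 10 could compete. Fallback: a halonium-triggered ipso-cyclisation of the methyl ether in place of π-acid catalysis on the phenol. It sets out from 3. Amidation as in step 3 gives 3-(4-methoxyphenyl)-N-methoxy-N,3-dimethylbutanamide F1. Addition of acetylide 8 as in step 5 gives the anisole ynone F2. ICl in CH2Cl2 at −78 °C should trigger ipso-iodocyclisation with loss of the O-methyl group to the 8-iodo spiro trienedione F3. Bu3SnH with catalytic Pd(PPh3)4 in THF then removes the vinylic iodine, and the route is rejoined at 10.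

2. Step 9. Facial selection at C10 may be poor if the conformational relay from C6 is weaker than argued, and some halogen may be transferred to the ring B enol ether. Fallback: thermodynamic control at C10 in place of kinetic control. It sets out from 13. The enolate 14 is brominated as before without regard to the face, giving 15 together with its (6S,10R) C10 epimer F4. The mixture is stirred with catalytic 1,8-diazabicyclo[5.4.0]undec-7-ene in CH2Cl2 at 23 °C. Reversible enolisation toward C10 should funnel F4 into the epimer with equatorial bromine anti to the axial C5, and the route is rejoined at 15.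

3. Step 7. Discrimination between the two enantiotopic alkenes may be weak because both C7 and C11 are fully substituted, and 1,2-reduction of a carbonyl could intervene. Fallback: discrimination of enantiotopic protons in place of enantiotopic alkenes. It sets out from 10. Cu(OAc)2, 1,2-bis(diphenylphosphino)benzene, (EtO)2MeSiH (2.5 equiv) and t-BuOH in toluene reduce both ring B alkenes to the achiral 14-silyloxy-15-norchamigr-7-ene-3,9-dione F5. Lithium bis[(R)-1-phenylethyl]amide with LiCl in THF at −78 °C, followed by Et3SiCl, should remove one of the enantiotopic axial protons at C2 and C4. This gives the C2=C3 silyl enol ether directly, and the route is rejoined at 13 without passing through 12.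

**Further compounds**

F1 | step 6 | 3-(4-methoxyphenyl)-N-methoxy-N,3-dimethylbutanamide | CON(C)C(=O)CC(C)(C)c1ccc(OC)cc1
F2 | step 6 | 1-{[tert-butyl(diphenyl)silyl]oxy}-6-(4-methoxyphenyl)-6-methylhept-2-yn-4-one | CC(C)(C)[Si](c1ccccc1)(c1ccccc1)OCC#CC(=O)CC(C)(C)c1ccc(OC)cc1
F3 | step 6 | 1-({[tert-butyl(diphenyl)silyl]oxy}methyl)-2-iodo-5,5-dimethylspiro[5.5]undeca-1,7,10-triene-3,9-dione | CC(C)(C)[Si](c1ccccc1)(c1ccccc1)OCC1=C(I)C(=O)CC(C)(C)C12C=CC(=O)C=C2
F4 | step 9 | (6S,10R)-10-bromo-14-[tert-butyl(diphenyl)silyl]oxy-3-(triethylsilyl)oxy-15-norchamigra-2,7-dien-9-one | CC(C)(C)[Si](c1ccccc1)(c1ccccc1)OCC1=CC(=O)[C@H](Br)C(C)(C)[C@]12CCC(O[Si](CC)(CC)CC)=CC2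
F5 | step 7 | 14-[tert-butyl(diphenyl)silyl]oxy-15-norchamigr-7-ene-3,9-dione (achiral) | CC(C)(C)[Si](c1ccccc1)(c1ccccc1)OCC1=CC(=O)CC(C)(C)C12CCC(=O)CC2
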